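A neighbour of this flask, with the same charge read at 20 s, is where I test at the end what I reckon here for 80 s.

    substrate ⇌ dormant form (K1 = 4.0, k1 = 0.016 s⁻¹)
    intermediate A ⇌ intermediate B (K2 = 0.16, k2 = 0.058 s⁻¹)
    intermediate D → side product (k3 = 0.0073 s⁻¹)
    intermediate B ⇌ intermediate D (K4 = 1.9, k4 = 0.024 s⁻¹)
    substrate → intermediate A (k5 = 0.034 s⁻¹)
    intermediate C → target (k6 = 0.0024 s⁻¹)
    substrate ⇌ intermediate C (K7 = 1.4, k7 = 0.18 s⁻¹)

substrate 20 mM; time 80 s

- the state of affairs at 80 s: stopped, and by what, or still going (it is still moving / forward and back rates have come level / all of the substrate has reacted)
- the target standing at 80 s, as a percentage of the substrate charged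

- the reaction counts as stopped when no species that holds the substrate changes by six tenths of a point or more over the second half of the time
- run time (flask): 80 s

- In this flask target has one source, intermediate C, so its yield is 0.0024 s⁻¹ times the time integral of intermediate C, counted in seconds of the full charge.
- Substrate and intermediate C exchange with a relaxation time τ of 3.24 s. Because that is far shorter than the run, I hold intermediate C at the equilibrium share f = 58.3 % of their joint pool.
- With no drain, that share gives a crude ceiling of 11.2 %.
- My carried quantity is the pool drain constant λ, the pseudo-first-order loss of the joint pool to intermediate A, dormant form and target, each weighted by the share that feeds it: 0.0222 s⁻¹.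
- For the lower estimate, dormant form never returns and the pool starts with intermediate C empty, which costs f·τ of the integral and, with the early excess of substrate, about (k1 + k5)·f·τ of the pool, so I get 4.29 %.
- For the upper estimate, the pool loses nothing to dormant form and there is no lag, so the drain is 0.0156 s⁻¹ and the yield 6.40 %.
- The pool still shrinks to 0.411 of itself over the second half, so I call this flask still moving.
- The forecast says it is still moving and 4.9 %, on the ground that the “time-integrated concentration over the run is about 20 s of the charge”. That sits inside my bracket.
- This flask gives: it is still moving, with target at 5.03 %. At 21.6 s the substrate's forward half-life toward intermediate C is 3.9 s, shorter than its 20 s toward intermediate A, and at 80.0 s intermediate C stands at 12.3 % beside substrate at 7.78 %. Left to 800 s, this flask reads 8.43 %, while the flask charged with 5.0 mM of substrate reads 5.03 % at 80 s. With λ = 0.0222 s⁻¹, my lower estimate for the neighbour read at 20 s is 1.59 %, and my upper estimate is 2.41 %. That neighbour reads 1.82 %.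

The constants used here are invented; the rest is arithmetic.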